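## Retrosynthetic overview

- The target is the 21-fold phenol of an eicosamethyl ether, released by BBr3. The ring B C4 hydroxyl comes from a formyl group (Dakin-type oxidation), and the ether from ring C (C1) to ring B (C5) comes from an SNAr of a ring C phenol on an AB fluoroaldehyde.
- The strategy rests on ring C: C1 to C5 all carry oxygen, C6 is the only C–H, and the crowded ether to ring D sits on C2. Cutting C1–C6 makes C1–C4 the four carbons of a squarate and C5–C6 a 1-methoxyvinyl group, with the ring D ether carried in as a squarate aryl ester.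
- The ring C phenol comes from thermal ring expansion of a 4-methoxy-4-(1-methoxyvinyl)cyclobutenone, itself made from the aryl methyl squarate of the DEFGH phenol, 1-methoxyvinyllithium and MeOTf.
- The DEFGH phenol comes from 3,4,5-trimethoxyphenol (ring H) by two turns of one cycle: squarate ester, vinyllithium/MeOTf, heat (ring G, then ring E), each followed by SNAr on 4-fluoro-3,5-dimethoxybenzaldehyde and Dakin oxidation (rings F and D).
- Rings are formed in the order G, E, C; rings A, B, D, F and H are purchased benzene rings.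

Key step: step 16

Remark: the quaternary carbon of the cyclobutenones and their lithium alkoxides is formed racemic and disappears on ring expansion, so no stereocontrol is needed. 4-Fluoro-3,5-dimethoxybenzaldehyde, 2,4,6-trimethoxyphenol and 1-bromo-3,5-difluorobenzene are taken as purchasable. 1-Methoxyvinyllithium 7 is a reagent solution that does not keep, so step 4 is a separate operation that is run afresh immediately before each of its uses (steps 5, 10 and 15), and the cold solution is transferred by cannula.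

Shorthand used in names (each group is the phenol minus its hydroxyl hydrogen):
- GH-oxy = 3,4,5-trimethoxy-2-(3,4,5-trimethoxyphenoxy)phenoxy (from 10)
- FGH-oxy = 3,5-dimethoxy-4-(GH-oxy)phenoxy (from 14)
- EFGH-oxy = 3,4,5-trimethoxy-2-(FGH-oxy)phenoxy (from 18)
- DEFGH-oxy = 3,5-dimethoxy-4-(EFGH-oxy)phenoxy (from 21)
- CDEFGH-oxy = 3,4,5-trimethoxy-2-(DEFGH-oxy)phenoxy (from 25)

## Route

Step 1
Reactants: 1 dimethyl squarate (3,4-dimethoxycyclobut-3-ene-1,2-dione)
Product: 2 sodium 2-methoxy-3,4-dioxocyclobut-1-en-1-olate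
Conditions: NaOH (1.0 equiv), MeOH/H2O, 0 °C → rt
Reagents that add atoms: sodium hydroxide, [Na+].[OH-]
Why: Saponification of a vinylogous ester by addition–elimination, which should stop after one methoxy group because the squarate monoanion is a delocalised vinylogous carboxylate that no longer accepts hydroxide.

Step 2
Reactants: 2 sodium 2-methoxy-3,4-dioxocyclobut-1-en-1-olate
Product: 3 3-chloro-4-methoxycyclobut-3-ene-1,2-dione
Conditions: (COCl)2, DMF (cat.), CH2Cl2, 0 °C → rt
Reagents that add atoms: oxalyl chloride, ClC(=O)C(=O)Cl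
Why: Vilsmeier-type conversion of a vinylogous carboxylate into the vinylogous acid chloride, the same reaction type that turns squaric acid into its dichloride.

Step 3
Reactants: 3 3-chloro-4-methoxycyclobut-3-ene-1,2-dione; 4 3,4,5-trimethoxyphenol
Product: 5 3-methoxy-4-(3,4,5-trimethoxyphenoxy)cyclobut-3-ene-1,2-dione
Conditions: i-Pr2NEt, CH2Cl2, −40 → 0 °C
Reagents that add atoms: none
Why: Vinylogous acyl substitution (addition–elimination) at the chlorine-bearing carbon by an unhindered phenol, chloride leaving far faster than methoxide.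

Step 4
Reactants: 6 methyl vinyl ether
Product: 7 1-methoxyvinyllithium (THF solution, used at once)
Conditions: t-BuLi, THF, −78 → 0 °C; recool to −78 °C
Reagents that add atoms: tert-butyllithium, [Li]C(C)(C)C
Why: Alpha-lithiation of an enol ether, in which t-BuLi removes the vinylic C–H on the oxygen-bearing carbon, acidified and directed by the methoxy oxygen, to give the standard acyl-anion-equivalent reagent.

Step 5
Reactants: 5 3-methoxy-4-(3,4,5-trimethoxyphenoxy)cyclobut-3-ene-1,2-dione; 7 1-methoxyvinyllithium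
Product: 9 racemic 3,4-dimethoxy-4-(1-methoxyvinyl)-2-(3,4,5-trimethoxyphenoxy)cyclobut-2-en-1-one, via lithium cyclobutenolate 8 (not isolated)
Conditions: 7 (THF solution from step 4) added to 5, THF, −78 °C; then MeOTf, −78 °C → rt
Reagents that add atoms: methyl triflate, COS(=O)(=O)C(F)(F)F
Why: 1,2-Addition of a hard alkenyllithium to the carbonyl bonded to the methoxy-bearing carbon, which is the vinylogous ester of the weaker aryloxy donor, the less hindered site and the one activated by lithium chelation to the neighbouring methoxy oxygen, followed by O-methylation of the tertiary alkoxide; the new quaternary stereocentre forms racemic.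

Step 6
Reactants: 9 racemic 3,4-dimethoxy-4-(1-methoxyvinyl)-2-(3,4,5-trimethoxyphenoxy)cyclobut-2-en-1-one
Product: 10 3,4,5-trimethoxy-2-(3,4,5-trimethoxyphenoxy)phenol (GH phenol)
Conditions: PhMe, 110 °C
Reagents that add atoms: none
Why: Moore rearrangement (4-pi ring opening with the methoxy group turning outward, 6-pi closure of the dienylketene, enolisation), which closes ring G and rehearses the key step on the smallest substrate.

Step 7
Reactants: 10 GH phenol; 11 4-fluoro-3,5-dimethoxybenzaldehyde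
Product: 12 3,5-dimethoxy-4-(GH-oxy)benzaldehyde
Conditions: Cs2CO3, DMSO, 110 °C
Reagents that add atoms: none
Why: Nucleophilic aromatic substitution in which the cesium phenoxide, which has only one ortho substituent, adds at the fluorine-bearing carbon para to the formyl group that stabilises the Meisenheimer intermediate.

Step 8
Reactants: 12 3,5-dimethoxy-4-(GH-oxy)benzaldehyde
Product: 14 3,5-dimethoxy-4-(GH-oxy)phenol (FGH phenol), via aryl formate 13 (not isolated)
Conditions: mCPBA, CH2Cl2, 0 °C → rt; wash; then K2CO3 (cat.), MeOH, rt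
Reagents that add atoms: mCPBA, OOC(=O)c1cccc(Cl)c1
Why: Baeyer–Villiger (Dakin-type) oxidation in which the electron-rich trioxygenated aryl group migrates in preference to hydrogen, followed by methanolysis of the formate.

Step 9
Reactants: 14 FGH phenol; 3 3-chloro-4-methoxycyclobut-3-ene-1,2-dione
Product: 15 3-methoxy-4-(FGH-oxy)cyclobut-3-ene-1,2-dione
Conditions: i-Pr2NEt, CH2Cl2, −40 → 0 °C
Reagents that add atoms: none
Why: Vinylogous acyl substitution as in step 3, on a phenol whose hydroxyl is flanked by two C–H positions.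

Step 10
Reactants: 15 3-methoxy-4-(FGH-oxy)cyclobut-3-ene-1,2-dione; 7 1-methoxyvinyllithium
Product: 17 racemic 3,4-dimethoxy-4-(1-methoxyvinyl)-2-(FGH-oxy)cyclobut-2-en-1-one, via lithium cyclobutenolate 16 (not isolated)
Conditions: 7 (fresh THF solution from step 4) added to 15, THF, −78 °C; then MeOTf, −78 °C → rt
Reagents that add atoms: methyl triflate, COS(=O)(=O)C(F)(F)F
Why: Regioselective 1,2-addition and O-methylation as in step 5, the bulkier aryloxy group shielding the other carbonyl still more; the quaternary stereocentre forms racemic.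

Step 11
Reactants: 17 racemic 3,4-dimethoxy-4-(1-methoxyvinyl)-2-(FGH-oxy)cyclobut-2-en-1-one
Product: 18 3,4,5-trimethoxy-2-(FGH-oxy)phenol (EFGH phenol)
Conditions: PhMe, 110 °C
Reagents that add atoms: none
Why: Moore rearrangement as in step 6, which closes ring E with the crowded ether to ring F already in place.

Step 12
Reactants: 18 EFGH phenol; 11 4-fluoro-3,5-dimethoxybenzaldehyde
Product: 19 3,5-dimethoxy-4-(EFGH-oxy)benzaldehyde
Conditions: Cs2CO3, DMSO, 110 °C
Reagents that add atoms: none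
Why: Nucleophilic aromatic substitution para to the formyl group, as in step 7.

Step 13
Reactants: 19 3,5-dimethoxy-4-(EFGH-oxy)benzaldehyde
Product: 21 3,5-dimethoxy-4-(EFGH-oxy)phenol (DEFGH phenol), via aryl formate 20 (not isolated)
Conditions: mCPBA, CH2Cl2, 0 °C → rt; wash; then K2CO3 (cat.), MeOH, rt
Reagents that add atoms: mCPBA, OOC(=O)c1cccc(Cl)c1
Why: Baeyer–Villiger (Dakin-type) oxidation with aryl migration, then formate methanolysis, as in step 8.

Step 14
Reactants: 21 DEFGH phenol; 3 3-chloro-4-methoxycyclobut-3-ene-1,2-dione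
Product: 22 3-methoxy-4-(DEFGH-oxy)cyclobut-3-ene-1,2-dione
Conditions: i-Pr2NEt, CH2Cl2, −40 → 0 °C
Reagents that add atoms: none
Why: Vinylogous acyl substitution as in step 3, which forms the future ring C–ring D ether from an unhindered phenol, so that this crowded ether never has to be made by coupling.

Step 15
Reactants: 22 3-methoxy-4-(DEFGH-oxy)cyclobut-3-ene-1,2-dione; 7 1-methoxyvinyllithium
Product: 24 racemic 3,4-dimethoxy-4-(1-methoxyvinyl)-2-(DEFGH-oxy)cyclobut-2-en-1-one, via lithium cyclobutenolate 23 (not isolated)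
Conditions: 7 (fresh THF solution from step 4) added to 22, THF, −78 °C; then MeOTf, −78 °C → rt
Reagents that add atoms: methyl triflate, COS(=O)(=O)C(F)(F)F
Why: 1,2-Addition of the alkenyllithium to the carbonyl that is the vinylogous ester of the aryloxy group (the more electrophilic, less hindered and methoxy-chelated one) and O-methylation of the alkoxide, which places the aryloxy carbon next to the remaining carbonyl; the quaternary stereocentre forms racemic.

Step 16
Reactants: 24 racemic 3,4-dimethoxy-4-(1-methoxyvinyl)-2-(DEFGH-oxy)cyclobut-2-en-1-one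
Product: 25 3,4,5-trimethoxy-2-(DEFGH-oxy)phenol (CDEFGH phenol)
Conditions: PhMe, 110 °C
Reagents that add atoms: none
Why: On heating, the cyclobutenone should open by conrotatory 4-pi cleavage of the bond between the carbonyl carbon and the quaternary carbon, the donor methoxy group on that carbon turning outward so that the 1-methoxyvinyl group points inward, next to the ketene. The dienylketene should then close by thermal disrotatory 6-pi electrocyclisation, forming the one new C–C bond between the ketene carbon and the vinyl CH2 and so ring C as a cyclohexa-2,4-dienone, which enolises to the phenol; the closest known reaction type is the Moore rearrangement of 4-alkenyl-4-alkoxycyclobutenones made from squarate esters. No stereocentre is formed, and the racemic quaternary carbon becomes aromatic C4 of ring C. The step needs torquoselectivity, secured by the strong preference of an alkoxy donor on the breaking bond for outward rotation, and it needs regiochemistry, which is fixed in 24: the aryloxy carbon is bonded to the ketene carbon and ends ortho to the new hydroxyl as C2, the three methoxy carbons become C3, C4 and C5, and the CH2 becomes C6–H. Closure of the Z-dienylketene is unimolecular and fast, so capture of the ketene by the electron-rich rings should not compete.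

Step 17
Reactants: 26 2,4,6-trimethoxyphenol; 27 1-bromo-3,5-difluorobenzene
Product: 28 1,3-difluoro-5-(2,4,6-trimethoxyphenoxy)benzene
Conditions: CuI (10 mol %), picolinic acid (20 mol %), K3PO4, DMSO, 90 °C
Reagents that add atoms: none
Why: Ullmann-type C–O coupling under conditions suited to 2,6-disubstituted phenols, at a temperature where the unactivated C–F bonds are not displaced.

Step 18
Reactants: 28 1,3-difluoro-5-(2,4,6-trimethoxyphenoxy)benzene
Product: 30 2,6-difluoro-4-(2,4,6-trimethoxyphenoxy)benzaldehyde, via aryllithium 29 (not isolated)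
Conditions: LiN(i-Pr)2, THF, −78 °C; then DMF, −78 → 0 °C; aq. HCl
Reagents that add atoms: N,N-dimethylformamide, CN(C)C=O
Why: Directed ortho-lithiation at the C–H between the two fluorine atoms, by far the most acidic site and the only one this amide base removes at −78 °C, followed by formylation of the aryllithium.

Step 19
Reactants: 30 2,6-difluoro-4-(2,4,6-trimethoxyphenoxy)benzaldehyde
Product: 31 2-fluoro-6-methoxy-4-(2,4,6-trimethoxyphenoxy)benzaldehyde
Conditions: NaOMe (1.05 equiv), MeOH/THF, 0 °C → rt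
Reagents that add atoms: sodium methoxide, [Na+].[O-]C
Why: Nucleophilic aromatic substitution of one of two equivalent fluorides ortho to the formyl group, the new methoxy group slowing a second substitution and fluoride leaving far better than the electron-rich aryloxide.

Step 20
Reactants: 25 CDEFGH phenol; 31 2-fluoro-6-methoxy-4-(2,4,6-trimethoxyphenoxy)benzaldehyde
Product: 32 2-methoxy-6-(CDEFGH-oxy)-4-(2,4,6-trimethoxyphenoxy)benzaldehyde
Conditions: Cs2CO3, DMF, 90 °C
Reagents that add atoms: none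
Why: Nucleophilic aromatic substitution of the fluoride ortho to the formyl group by the ring C phenoxide, which forms the ether between C1 of ring C and C5 of ring B.

Step 21
Reactants: 32 2-methoxy-6-(CDEFGH-oxy)-4-(2,4,6-trimethoxyphenoxy)benzaldehyde
Product: 34 2-methoxy-6-(CDEFGH-oxy)-4-(2,4,6-trimethoxyphenoxy)phenol, via aryl formate 33 (not isolated)
Conditions: mCPBA, CH2Cl2, 0 °C → rt; wash; then K2CO3 (cat.), MeOH, rt
Reagents that add atoms: mCPBA, OOC(=O)c1cccc(Cl)c1
Why: Baeyer–Villiger (Dakin-type) oxidation of a 2,4,6-trioxygenated benzaldehyde, in which aryl migration is strongly favoured, then formate methanolysis to place the C4 oxygen of ring B.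

Step 22
Reactants: 34 2-methoxy-6-(CDEFGH-oxy)-4-(2,4,6-trimethoxyphenoxy)phenol
Product: 35 CNP0175816.0
Conditions: BBr3 (excess), CH2Cl2, −78 °C → rt; MeOH/H2O, under argon
Reagents that add atoms: none
Why: Lewis acid cleavage of all twenty methyl aryl ethers by bromide attack at methyl, the diaryl ether bonds offering no sp3 carbon and staying intact.

## Compound list

1 | dimethyl squarate (3,4-dimethoxycyclobut-3-ene-1,2-dione) | COC1=C(OC)C(=O)C1=O | starting material
2 | sodium 2-methoxy-3,4-dioxocyclobut-1-en-1-olate | [Na+].COC1=C([O-])C(=O)C1=O | intermediate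
3 | 3-chloro-4-methoxycyclobut-3-ene-1,2-dione | COC1=C(Cl)C(=O)C1=O | intermediate
4 | 3,4,5-trimethoxyphenol (ring H) | COc1cc(O)cc(OC)c1OC | starting material
5 | 3-methoxy-4-(3,4,5-trimethoxyphenoxy)cyclobut-3-ene-1,2-dione | COC1=C(Oc2cc(OC)c(OC)c(OC)c2)C(=O)C1=O | intermediate
6 | methyl vinyl ether | COC=C | starting material
7 | 1-methoxyvinyllithium | [Li]C(=C)OC | intermediate
8 | lithium 2-methoxy-1-(1-methoxyvinyl)-4-oxo-3-(3,4,5-trimethoxyphenoxy)cyclobut-2-en-1-olate (racemic) | C=C(OC)C1(O[Li])C(OC)=C(Oc2cc(OC)c(OC)c(OC)c2)C1=O | intermediate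
9 | 3,4-dimethoxy-4-(1-methoxyvinyl)-2-(3,4,5-trimethoxyphenoxy)cyclobut-2-en-1-one (racemic) | C=C(OC)C1(OC)C(OC)=C(Oc2cc(OC)c(OC)c(OC)c2)C1=O | intermediate
10 | 3,4,5-trimethoxy-2-(3,4,5-trimethoxyphenoxy)phenol (GH phenol) | Oc1cc(OC)c(OC)c(OC)c1Oc1cc(OC)c(OC)c(OC)c1 | intermediate
11 | 4-fluoro-3,5-dimethoxybenzaldehyde | COc1cc(C=O)cc(OC)c1F | starting material
12 | 3,5-dimethoxy-4-(GH-oxy)benzaldehyde | O=Cc1cc(OC)c(Oc2cc(OC)c(OC)c(OC)c2Oc2cc(OC)c(OC)c(OC)c2)c(OC)c1 | intermediate
13 | 3,5-dimethoxy-4-(GH-oxy)phenyl formate | O=COc1cc(OC)c(Oc2cc(OC)c(OC)c(OC)c2Oc2cc(OC)c(OC)c(OC)c2)c(OC)c1 | intermediate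
14 | 3,5-dimethoxy-4-(GH-oxy)phenol (FGH phenol) | Oc1cc(OC)c(Oc2cc(OC)c(OC)c(OC)c2Oc2cc(OC)c(OC)c(OC)c2)c(OC)c1 | intermediate
15 | 3-methoxy-4-(FGH-oxy)cyclobut-3-ene-1,2-dione | COC1=C(Oc2cc(OC)c(Oc3cc(OC)c(OC)c(OC)c3Oc3cc(OC)c(OC)c(OC)c3)c(OC)c2)C(=O)C1=O | intermediate
16 | lithium 2-methoxy-1-(1-methoxyvinyl)-4-oxo-3-(FGH-oxy)cyclobut-2-en-1-olate (racemic) | C=C(OC)C1(O[Li])C(OC)=C(Oc2cc(OC)c(Oc3cc(OC)c(OC)c(OC)c3Oc3cc(OC)c(OC)c(OC)c3)c(OC)c2)C1=O | intermediate
17 | 3,4-dimethoxy-4-(1-methoxyvinyl)-2-(FGH-oxy)cyclobut-2-en-1-one (racemic) | C=C(OC)C1(OC)C(OC)=C(Oc2cc(OC)c(Oc3cc(OC)c(OC)c(OC)c3Oc3cc(OC)c(OC)c(OC)c3)c(OC)c2)C1=O | intermediate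
18 | 3,4,5-trimethoxy-2-(FGH-oxy)phenol (EFGH phenol) | Oc1cc(OC)c(OC)c(OC)c1Oc1cc(OC)c(Oc2cc(OC)c(OC)c(OC)c2Oc2cc(OC)c(OC)c(OC)c2)c(OC)c1 | intermediate
19 | 3,5-dimethoxy-4-(EFGH-oxy)benzaldehyde | O=Cc1cc(OC)c(Oc2cc(OC)c(OC)c(OC)c2Oc2cc(OC)c(Oc3cc(OC)c(OC)c(OC)c3Oc3cc(OC)c(OC)c(OC)c3)c(OC)c2)c(OC)c1 | intermediate
20 | 3,5-dimethoxy-4-(EFGH-oxy)phenyl formate | O=COc1cc(OC)c(Oc2cc(OC)c(OC)c(OC)c2Oc2cc(OC)c(Oc3cc(OC)c(OC)c(OC)c3Oc3cc(OC)c(OC)c(OC)c3)c(OC)c2)c(OC)c1 | intermediate
21 | 3,5-dimethoxy-4-(EFGH-oxy)phenol (DEFGH phenol) | Oc1cc(OC)c(Oc2cc(OC)c(OC)c(OC)c2Oc2cc(OC)c(Oc3cc(OC)c(OC)c(OC)c3Oc3cc(OC)c(OC)c(OC)c3)c(OC)c2)c(OC)c1 | intermediate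
22 | 3-methoxy-4-(DEFGH-oxy)cyclobut-3-ene-1,2-dione | COC1=C(Oc2cc(OC)c(Oc3cc(OC)c(OC)c(OC)c3Oc3cc(OC)c(Oc4cc(OC)c(OC)c(OC)c4Oc4cc(OC)c(OC)c(OC)c4)c(OC)c3)c(OC)c2)C(=O)C1=O | intermediate
23 | lithium 2-methoxy-1-(1-methoxyvinyl)-4-oxo-3-(DEFGH-oxy)cyclobut-2-en-1-olate (racemic) | C=C(OC)C1(O[Li])C(OC)=C(Oc2cc(OC)c(Oc3cc(OC)c(OC)c(OC)c3Oc3cc(OC)c(Oc4cc(OC)c(OC)c(OC)c4Oc4cc(OC)c(OC)c(OC)c4)c(OC)c3)c(OC)c2)C1=O | intermediate
24 | 3,4-dimethoxy-4-(1-methoxyvinyl)-2-(DEFGH-oxy)cyclobut-2-en-1-one (racemic) | C=C(OC)C1(OC)C(OC)=C(Oc2cc(OC)c(Oc3cc(OC)c(OC)c(OC)c3Oc3cc(OC)c(Oc4cc(OC)c(OC)c(OC)c4Oc4cc(OC)c(OC)c(OC)c4)c(OC)c3)c(OC)c2)C1=O | intermediate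
25 | 3,4,5-trimethoxy-2-(DEFGH-oxy)phenol (CDEFGH phenol) | Oc1cc(OC)c(OC)c(OC)c1Oc1cc(OC)c(Oc2cc(OC)c(OC)c(OC)c2Oc2cc(OC)c(Oc3cc(OC)c(OC)c(OC)c3Oc3cc(OC)c(OC)c(OC)c3)c(OC)c2)c(OC)c1 | intermediate
26 | 2,4,6-trimethoxyphenol (ring A) | COc1cc(OC)c(O)c(OC)c1 | starting material
27 | 1-bromo-3,5-difluorobenzene | Fc1cc(F)cc(Br)c1 | starting material
28 | 1,3-difluoro-5-(2,4,6-trimethoxyphenoxy)benzene | COc1cc(OC)c(Oc2cc(F)cc(F)c2)c(OC)c1 | intermediate
29 | [2,6-difluoro-4-(2,4,6-trimethoxyphenoxy)phenyl]lithium | COc1cc(OC)c(Oc2cc(F)c([Li])c(F)c2)c(OC)c1 | intermediate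
30 | 2,6-difluoro-4-(2,4,6-trimethoxyphenoxy)benzaldehyde | COc1cc(OC)c(Oc2cc(F)c(C=O)c(F)c2)c(OC)c1 | intermediate
31 | 2-fluoro-6-methoxy-4-(2,4,6-trimethoxyphenoxy)benzaldehyde | COc1cc(OC)c(Oc2cc(F)c(C=O)c(OC)c2)c(OC)c1 | intermediate
32 | 2-methoxy-6-(CDEFGH-oxy)-4-(2,4,6-trimethoxyphenoxy)benzaldehyde | COc1cc(OC)c(Oc2cc(OC)c(C=O)c(Oc3cc(OC)c(OC)c(OC)c3Oc3cc(OC)c(Oc4cc(OC)c(OC)c(OC)c4Oc4cc(OC)c(Oc5cc(OC)c(OC)c(OC)c5Oc5cc(OC)c(OC)c(OC)c5)c(OC)c4)c(OC)c3)c2)c(OC)c1 | intermediate
33 | 2-methoxy-6-(CDEFGH-oxy)-4-(2,4,6-trimethoxyphenoxy)phenyl formate | COc1cc(OC)c(Oc2cc(OC)c(OC=O)c(Oc3cc(OC)c(OC)c(OC)c3Oc3cc(OC)c(Oc4cc(OC)c(OC)c(OC)c4Oc4cc(OC)c(Oc5cc(OC)c(OC)c(OC)c5Oc5cc(OC)c(OC)c(OC)c5)c(OC)c4)c(OC)c3)c2)c(OC)c1 | intermediate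
34 | 2-methoxy-6-(CDEFGH-oxy)-4-(2,4,6-trimethoxyphenoxy)phenol (eicosamethyl ether of the target) | COc1cc(OC)c(Oc2cc(OC)c(O)c(Oc3cc(OC)c(OC)c(OC)c3Oc3cc(OC)c(Oc4cc(OC)c(OC)c(OC)c4Oc4cc(OC)c(Oc5cc(OC)c(OC)c(OC)c5Oc5cc(OC)c(OC)c(OC)c5)c(OC)c4)c(OC)c3)c2)c(OC)c1 | intermediate
35 | CNP0175816.0 (octameric aryl ether with 21 free hydroxyl groups, no stereocentre) | Oc1cc(O)c(Oc2cc(O)c(O)c(Oc3cc(O)c(O)c(O)c3Oc3cc(O)c(Oc4cc(O)c(O)c(O)c4Oc4cc(O)c(Oc5cc(O)c(O)c(O)c5Oc5cc(O)c(O)c(O)c5)c(O)c4)c(O)c3)c2)c(O)c1 | target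

## Step count and risks

Total step count: 22 (step 4, the preparation of reagent 7, is repeated before each of its three uses). Longest linear sequence: 18 steps (steps 1 to 3, 5 to 16, then 20 to 22). Steps 17 to 19 form the AB branch and step 4 supplies the reagent.

The three steps most likely to fail:

1. Step 16 (key step). The ketene released on ring opening may be consumed before it closes: inward rotation of the methoxy group would give a dienylketene that cannot cyclise, traces of water may capture the ketene, or the enol ether may be hydrolysed on handling so that no 6-pi system remains. The fallback brings ring C in as an intact arene. It sets out from 21: an Ullmann ether coupling (CuI, N,N-dimethylglycine, Cs2CO3, dioxane, 100 °C) with 2-bromo-3,4,5-trimethoxybenzaldehyde, in which the ortho formyl group assists copper insertion and the phenol is unhindered, should give 3,4,5-trimethoxy-2-(DEFGH-oxy)benzaldehyde F1. mCPBA in CH2Cl2 should then give 3,4,5-trimethoxy-2-(DEFGH-oxy)phenyl formate F2, and K2CO3 in MeOH should release the phenol, which is compound 25, where the route is rejoined.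

2. Step 15. Site selectivity between the two carbonyl groups may be lost once the aryloxy group is a bulky pentamer, and attack at the carbonyl next to the aryloxy-bearing carbon would lead to the regioisomeric phenol after heating. The fallback makes the two carbonyl groups equivalent. It sets out from 21 (2 equiv), which with 3,4-dichlorocyclobut-3-ene-1,2-dione (i-Pr2NEt, CH2Cl2, −40 °C) should give the symmetrical diaryl squarate 3,4-bis(DEFGH-oxy)cyclobut-3-ene-1,2-dione F3. Addition of 7 (fresh solution from step 4) at −78 °C should give lithium 1-(1-methoxyvinyl)-4-oxo-2,3-bis(DEFGH-oxy)cyclobut-2-en-1-olate F4, and MeOTf should cap it as racemic 4-methoxy-4-(1-methoxyvinyl)-2,3-bis(DEFGH-oxy)cyclobut-2-en-1-one F5. One equivalent of NaOMe in MeOH/THF at −40 °C, followed by aqueous work-up, should then exchange only the aryloxy group on the enone beta carbon (vinylogous transesterification, aryloxide being the better leaving group). This gives 24, where the route is rejoined, and returns one equivalent of 21.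

3. Step 12 (the same concern applies to step 7). Addition of the phenoxide at a fluorine-bearing carbon flanked by two methoxy groups may be slow, so that base-induced degradation of the aldehyde outruns substitution. The fallback replaces the Meisenheimer pathway by copper catalysis: from 18, an Ullmann ether coupling with 4-bromo-3,5-dimethoxybenzaldehyde (CuI, picolinic acid, K3PO4, DMSO, 100 °C) should give 19 directly, where the route is rejoined; no compound outside the list is made (F0).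

Further compounds

F1 | step 16 | 3,4,5-trimethoxy-2-(DEFGH-oxy)benzaldehyde | O=Cc1cc(OC)c(OC)c(OC)c1Oc1cc(OC)c(Oc2cc(OC)c(OC)c(OC)c2Oc2cc(OC)c(Oc3cc(OC)c(OC)c(OC)c3Oc3cc(OC)c(OC)c(OC)c3)c(OC)c2)c(OC)c1
F2 | step 16 | 3,4,5-trimethoxy-2-(DEFGH-oxy)phenyl formate | O=COc1cc(OC)c(OC)c(OC)c1Oc1cc(OC)c(Oc2cc(OC)c(OC)c(OC)c2Oc2cc(OC)c(Oc3cc(OC)c(OC)c(OC)c3Oc3cc(OC)c(OC)c(OC)c3)c(OC)c2)c(OC)c1
F3 | step 15 | 3,4-bis(DEFGH-oxy)cyclobut-3-ene-1,2-dione | O=C1C(=O)C(Oc2cc(OC)c(Oc3cc(OC)c(OC)c(OC)c3Oc3cc(OC)c(Oc4cc(OC)c(OC)c(OC)c4Oc4cc(OC)c(OC)c(OC)c4)c(OC)c3)c(OC)c2)=C1Oc2cc(OC)c(Oc3cc(OC)c(OC)c(OC)c3Oc3cc(OC)c(Oc4cc(OC)c(OC)c(OC)c4Oc4cc(OC)c(OC)c(OC)c4)c(OC)c3)c(OC)c2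
F4 | step 15 | lithium 1-(1-methoxyvinyl)-4-oxo-2,3-bis(DEFGH-oxy)cyclobut-2-en-1-olate (racemic) | C=C(OC)C1(O[Li])C(Oc2cc(OC)c(Oc3cc(OC)c(OC)c(OC)c3Oc3cc(OC)c(Oc4cc(OC)c(OC)c(OC)c4Oc4cc(OC)c(OC)c(OC)c4)c(OC)c3)c(OC)c2)=C(Oc2cc(OC)c(Oc3cc(OC)c(OC)c(OC)c3Oc3cc(OC)c(Oc4cc(OC)c(OC)c(OC)c4Oc4cc(OC)c(OC)c(OC)c4)c(OC)c3)c(OC)c2)C1=O
F5 | step 15 | 4-methoxy-4-(1-methoxyvinyl)-2,3-bis(DEFGH-oxy)cyclobut-2-en-1-one (racemic) | C=C(OC)C1(OC)C(Oc2cc(OC)c(Oc3cc(OC)c(OC)c(OC)c3Oc3cc(OC)c(Oc4cc(OC)c(OC)c(OC)c4Oc4cc(OC)c(OC)c(OC)c4)c(OC)c3)c(OC)c2)=C(Oc2cc(OC)c(Oc3cc(OC)c(OC)c(OC)c3Oc3cc(OC)c(Oc4cc(OC)c(OC)c(OC)c4Oc4cc(OC)c(OC)c(OC)c4)c(OC)c3)c(OC)c2)C1=O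
F0 | step 12 | none | none
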